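The readings were generated by integration on assumed constants; the scatter is artificial.

Which flask keeps the highest share of target against cross product?

all flasks: starting material 0.11 M; gas 4.8 mM (held)

| run | second substrate | temperature | remark | time |
|---|---|---|---|---|
| green | 0.15 M | 80 °C | run made earlier |  |
| teal | 0.24 M | 102 °C | run made earlier |  |
| eta | 0.110 M |  | at 70 °C until 1.5 min, from then on at 110 °C | 3.0 min |
| beta | 0.110 M | 110 °C |  | 3.0 min |
| theta | 0.110 M | 70 °C |  | 3.0 min |
| alpha | 0.110 M | 90 °C |  | 3.0 min |

| run | time / min | target / % | cross product / % |
|---|---|---|---|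
| green | 0.833 | 0.8 | 35.1 |
| green | 3.00 | 4.3 | 69.0 |
| green | 4.00 | 6.2 | 74.0 |
| green | 6.00 | 7.8 | 81.1 |
| green | 12.0 | 10.1 | 86.7 |
| teal | 0.500 | 0.8 | 71.8 |
| teal | 1.00 | 0 | 89.5 |
| teal | 1.50 | 0 | 95.9 |
| teal | 2.00 | 0.4 | 97.4 |
| teal | 2.50 | 2.4 | 98.8 |
| teal | 3.00 | 0.9 | 99.5 |

(each reading ± 1 percentage point)

- the flask that comes out highest in share of target in all that became target or cross product, or "all alike" when all lie within 1.5 percentage points (eta / beta / theta / alpha / all alike)
- share of target in all that became target or cross product, eta
- share of target in all that became target or cross product, beta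
- share of target in all that became target or cross product, theta
- share of target in all that became target or cross product, alpha

- the earlier runs were read with a standard deviation of 1 percentage point
- at the start none of the gas is in solution
- a reading or a percentage of target counts all its forms, free or not

1. First rung: cross product. The green run reads 35.1% cross product against 0.8% target at 0.833 min, far more, so cross product is the clock to reckon and target the slow remainder.

2. Read as second order, that green reading gives k = 0.0674 M⁻¹ s⁻¹ at 80 °C. The teal reading at 0.500 min gives 0.222 M⁻¹ s⁻¹ at 102 °C. Both carry the scatter. Here k is taken to grow by a constant factor per degree, stretched beyond the two runs.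

3. Theta's k is then 0.0392 M⁻¹ s⁻¹, so 3.87 min is its cross clock, the reciprocal of k times c(starting material), the time in which equal charges lose half to cross product. With n clocks elapsed, the cross fraction is n over one plus n, leaving aside what target takes.

4. Alpha's clock is 1.31 min and beta's 0.442 min. Beta passes its clock early, well inside 3.0 min, while theta's clock is longer than the run. Eta runs 3.78 clocks, 3.40 of them in its hot half. Cross fractions: theta 43.7%, alpha 69.7%, eta 79.1%, beta 87.2%.

5. Second rung: target. Green reads 4.3% at 3.00 min, while teal, hotter and with more second substrate, reads less, 0.9% at 3.00 min. This reckoning holds green's figure for every flask, giving shares of 8.96% for theta, 5.81% for alpha, 5.16% for eta and 4.70% for beta.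

6. The forecast names theta: eta 7.8%, beta 4.9%, theta 8.6%, alpha 6.4%, on the ground “Target therefore has the lower barrier, and cold favours it”. It agrees on the winner but puts eta higher than the reckoning above, 7.8% against 5.16%.

7. The flasks give eta 7.91%, beta 6.10%, theta 12.5%, alpha 8.01%: theta leads by 4.5 percentage points over alpha, the next.

    starting material + reagent → target (k = 3.87 M⁻¹ s⁻¹, Ea = 36.0 kJ mol⁻¹)
    second substrate + reagent → second product (k = 4.88 M⁻¹ s⁻¹, Ea = 56.0 kJ mol⁻¹)
    starting material + second substrate → cross product (k = 0.363 M⁻¹ s⁻¹, Ea = 62.0 kJ mol⁻¹)
    gas ⇌ reagent, rate k4*(csat - [reagent]) (kL = 0.0191 s⁻¹)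
    reagent + target ⇌ idle adduct, settled at all times (K = 392 M⁻¹, ΔH = −55.0 kJ mol⁻¹)
    (constants at 110 °C)

Across the flasks, target at 3.00 min, all its forms counted, lies between 5.46% in beta and 6.45% in eta, while cross product runs from 40.9% in theta to 84.0% in beta. Theta's clock gave 43.7% cross product against 40.9% in the flask. A neighbour flask like theta, but with second substrate at 0.028 M, is pseudo-first-order in excess starting material, and there the same clock gives 13.7% cross product against 12.1% in the flask. Theta is not at rest: 53% starting material remains at 3.00 min. At 30.0 min its share stands at 31.0%, with 0.522% starting material left and, counted in target, 28.4% idle adduct.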